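**Strategy.** The ten-membered carbocycle is disconnected at C-8–C-9 (germacrane numbering) by an anionic oxy-Cope ring expansion. The step exploits the cis C-4=C-5 olefin of this ring, which is the memory of a cyclohexene. A carvone-derived 1-alkenyl-6-isopropenylcyclohex-2-en-1-ol carrying an (E)-vinylsilane expands from six to ten ring atoms, forming C-8–C-9 and cleaving C-1–C-6. In one operation it sets the E C-1(10) olefin, C-8 (silicon as masked oxygen) and, by protonation of the transannular enolate, C-7. The single stereocentre of carvone is thereby relayed to C-3, C-6, C-7, C-8 and the epoxide; the epoxyangelate arrives by Sharpless epoxidation.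

Key step: step 7

Remark: germacrane numbering (C-1 to C-15; lactone carbonyl C-12, exocyclic methylene C-13) is used for the ten-membered-ring compounds and the atoms that become them; α/β refer to the usual germacranolide projection (H-7 α). TBS = tert-butyldimethylsilyl. Compounds 1, 8 and 31 and all reagents are taken as commercial.

**Step 1**
Reactants: 1 (S)-carvone
Product: 2 (1S,4S,6S)-1-methyl-4-(prop-1-en-2-yl)-7-oxabicyclo[4.1.0]heptan-2-one
Conditions: 30% H2O2, NaOH (aq), MeOH, 0 °C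
Reagents that add atoms: hydrogen peroxide, OO
Why: Weitz–Scheffer nucleophilic epoxidation of the enone, in which hydroperoxide should add to the β-carbon anti to the isopropenyl group so that the epoxide is trans to it (substrate control).

**Step 2**
Reactants: 2 (1S,4S,6S)-1-methyl-4-(prop-1-en-2-yl)-7-oxabicyclo[4.1.0]heptan-2-one
Product: 5 (1S,5R)-2-methyl-5-(prop-1-en-2-yl)cyclohex-2-en-1-ol, via epoxy hydrazone 3 (not isolated), via alkenyl diazene 4 (not isolated)
Conditions: N2H4·H2O, AcOH (cat.), MeOH, 0 °C → rt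
Reagents that add atoms: none
Why: Wharton transposition (hydrazone, epoxide opening, loss of N2) leaves the C–O bond of the former β-carbon untouched, so the carbinol stays trans to the isopropenyl group and trans-carveol of the required absolute series results.

**Step 3**
Reactants: 5 (1S,5R)-2-methyl-5-(prop-1-en-2-yl)cyclohex-2-en-1-ol
Product: 6 tert-butyldimethyl{[(1S,5R)-2-methyl-5-(prop-1-en-2-yl)cyclohex-2-en-1-yl]oxy}silane
Conditions: TBSCl, imidazole, DMF, rt
Reagents that add atoms: tert-butyldimethylsilyl chloride, C[Si](C)(Cl)C(C)(C)C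
Why: Standard silylation of a secondary allylic alcohol; no stereocentre is touched.

**Step 4**
Reactants: 6 tert-butyldimethyl{[(1S,5R)-2-methyl-5-(prop-1-en-2-yl)cyclohex-2-en-1-yl]oxy}silane
Product: 7 (4S,6R)-4-[(tert-butyldimethylsilyl)oxy]-3-methyl-6-(prop-1-en-2-yl)cyclohex-2-en-1-one
Conditions: CrO3, 3,5-dimethylpyrazole, CH2Cl2, −20 °C
Reagents that add atoms: chromium trioxide, O=[Cr](=O)=O
Why: Allylic oxidation with the hexavalent chromium–pyrazole complex should convert the only ring allylic methylene into the conjugated enone carbonyl (future C-6), leaving both stereocentres intact.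

**Step 5**
Reactants: 8 tert-butyl(but-3-yn-1-yloxy)dimethylsilane
Product: 10 benzyl{4-[(tert-butyldimethylsilyl)oxy]but-1-yn-1-yl}dimethylsilane, via lithium acetylide 9 (not isolated)
Conditions: n-BuLi, THF, −78 °C; then benzylchlorodimethylsilane, −78 °C → rt
Reagents that add atoms: benzylchlorodimethylsilane, C[Si](C)(Cl)Cc1ccccc1
Why: Deprotonation of the terminal alkyne and C-silylation of the acetylide.

**Step 6**
Reactants: 7 (4S,6R)-4-[(tert-butyldimethylsilyl)oxy]-3-methyl-6-(prop-1-en-2-yl)cyclohex-2-en-1-one, 10 benzyl{4-[(tert-butyldimethylsilyl)oxy]but-1-yn-1-yl}dimethylsilane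
Product: 13 (1R,4S,6R)-1-{(E)-1-[benzyl(dimethyl)silyl]-4-[(tert-butyldimethylsilyl)oxy]but-1-en-2-yl}-4-[(tert-butyldimethylsilyl)oxy]-3-methyl-6-(prop-1-en-2-yl)cyclohex-2-en-1-ol, via titanium alkyne complex 11 (not isolated), via oxatitanacyclopentene 12 (not isolated)
Conditions: Ti(OiPr)4, iPrMgCl (2 equiv per Ti), Et2O, −78 → −50 °C; then 7, −50 → −20 °C; aq. NH4Cl
Reagents that add atoms: none
Why: Titanium alkoxide-mediated alkyne–carbonyl reductive coupling (Kulinkovich-type divalent titanium reagent): the ketone should insert at the alkyne carbon remote from silicon and anti to the neighbouring isopropenyl group (new carbinol stereocentre), and protonolysis of the α-silyl C–Ti bond with retention gives the E-vinylsilane with silicon trans to the carbinol carbon.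

**Step 7**
Reactants: 13 (1R,4S,6R)-1-{(E)-1-[benzyl(dimethyl)silyl]-4-[(tert-butyldimethylsilyl)oxy]but-1-en-2-yl}-4-[(tert-butyldimethylsilyl)oxy]-3-methyl-6-(prop-1-en-2-yl)cyclohex-2-en-1-ol
Product: 16 (2Z,4S,6E,9R,10S)-9-[benzyl(dimethyl)silyl]-4-[(tert-butyldimethylsilyl)oxy]-10-{2-[(tert-butyldimethylsilyl)oxy]ethyl}-3,7-dimethylcyclodeca-2,6-dien-1-one, via potassium alkoxide 14 (not isolated), via potassium dienolate 15 (not isolated)
Conditions: KH, 18-crown-6, THF, 0 °C → rt; then inverse quench into AcOH, THF, −78 °C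
Reagents that add atoms: none
Why: KH/18-crown-6 gives the naked tertiary alkoxide 14, which should undergo an anionic oxy-Cope [3,3] sigmatropic shift through a chair transition state in which the alkenyl group on the carbinol carbon and the isopropenyl group (trans on the cyclohexene) are both equatorial; C-8–C-9 forms as C-1–C-6 breaks and the charge ends in dienolate 15. The closest known reaction type is the anionic oxy-Cope ring expansion of trans-1,2-dialkenylcyclohexanols to cyclodeca-1,5-dienones used for germacranes. The ten-membered ring is closed by a concerted six-to-ten ring expansion (bond made between the two exocyclic olefin termini in a six-centre chair array), the cis C-4=C-5 olefin being carried over from the cyclohexene and the E C-1(10) olefin dictated by the chair. C-8 is set by the E geometry of the vinylsilane (silyl group equatorial in the chair) together with the C-1/C-6 configuration relayed from carvone, giving 8β-silicon; C-7 is set when the planar cross-conjugated dienolate, one face of which is spanned by the C-8–C-9–C-10=C-1–C-2 bridge, is protonated on its open face (7α-H). The step needs the chair [3,3] path through the two exocyclic alkenes rather than a shift through the ring olefin, a [1,3] shift, a carbon-to-oxygen silyl shift or β-elimination from the enolate: the trans-diequatorial alkenyl groups secure the first two, silicon trans to the alkoxide cannot reach oxygen, and silicon, unlike an alkoxy group, is no leaving group.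

**Step 8**
Reactants: 16 (2Z,4S,6E,9R,10S)-9-[benzyl(dimethyl)silyl]-4-[(tert-butyldimethylsilyl)oxy]-10-{2-[(tert-butyldimethylsilyl)oxy]ethyl}-3,7-dimethylcyclodeca-2,6-dien-1-one
Product: 17 (1R,2Z,4S,6E,9R,10S)-9-[benzyl(dimethyl)silyl]-4-[(tert-butyldimethylsilyl)oxy]-10-{2-[(tert-butyldimethylsilyl)oxy]ethyl}-3,7-dimethylcyclodeca-2,6-dien-1-ol
Conditions: NaBH4, CeCl3·7H2O, MeOH, −40 °C
Reagents that add atoms: none
Why: Luche 1,2-reduction of the cis-enone; hydride should attack C-6 on the face opposite the transannular bridge (the face already used by the proton at C-7), giving the 6α-alcohol.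

**Step 9**
Reactants: 17 (1R,2Z,4S,6E,9R,10S)-9-[benzyl(dimethyl)silyl]-4-[(tert-butyldimethylsilyl)oxy]-10-{2-[(tert-butyldimethylsilyl)oxy]ethyl}-3,7-dimethylcyclodeca-2,6-dien-1-ol
Product: 18 (1R,2Z,4S,6E,9R,10S)-9-[benzyl(dimethyl)silyl]-4-[(tert-butyldimethylsilyl)oxy]-10-(2-hydroxyethyl)-3,7-dimethylcyclodeca-2,6-dien-1-ol
Conditions: PPTS, MeOH, rt
Reagents that add atoms: none
Why: Acid-catalysed methanolysis should cleave the primary silyl ether much faster than the hindered secondary allylic one.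

**Step 10**
Reactants: 18 (1R,2Z,4S,6E,9R,10S)-9-[benzyl(dimethyl)silyl]-4-[(tert-butyldimethylsilyl)oxy]-10-(2-hydroxyethyl)-3,7-dimethylcyclodeca-2,6-dien-1-ol
Product: 21 8β-[benzyl(dimethyl)silyl]-3β-[(tert-butyldimethylsilyl)oxy]-13-norgermacra-1(10)E,4Z-dien-12,6α-olide, via hydroxy aldehyde 19 (not isolated), via lactol 20 (not isolated)
Conditions: TEMPO (cat.), PhI(OAc)2, CH2Cl2, rt
Reagents that add atoms: none
Why: Oxoammonium oxidation of the primary alcohol, lactol formation with the 6α-hydroxyl and further oxidation should give the trans-fused γ-lactone; because the C-8 oxygen is still masked as silicon, only the 12,6-lactone can form.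

**Step 11**
Reactants: 21 8β-[benzyl(dimethyl)silyl]-3β-[(tert-butyldimethylsilyl)oxy]-13-norgermacra-1(10)E,4Z-dien-12,6α-olide
Product: 25 8β-[benzyl(dimethyl)silyl]-3β-[(tert-butyldimethylsilyl)oxy]germacra-1(10)E,4Z,11(13)-trien-12,6α-olide, via lithium enolate 22 (not isolated), via Mannich base 23 (not isolated), via trimethylammonium iodide 24 (not isolated)
Conditions: LiN(iPr)2, THF, −78 °C; CH2=NMe2+ I−, −78 → 0 °C; then MeI, MeOH, rt; then aq. NaHCO3, EtOAc, rt
Reagents that add atoms: N,N-dimethylmethyleneiminium iodide (Eschenmoser's salt), C=[N+](C)C.[I-]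
Why: α-Methylenation of the lactone by Mannich reaction of its enolate, quaternisation and Hofmann-type elimination; it is placed before any ester is present.

**Step 12**
Reactants: 25 8β-[benzyl(dimethyl)silyl]-3β-[(tert-butyldimethylsilyl)oxy]germacra-1(10)E,4Z,11(13)-trien-12,6α-olide
Product: 26 8β-[benzyl(dimethyl)silyl]-3β-hydroxygermacra-1(10)E,4Z,11(13)-trien-12,6α-olide
Conditions: HF·pyridine, pyridine, THF, 0 °C → rt
Reagents that add atoms: none
Why: Buffered fluoride cleavage of the silyl ether; the carbon-bound benzyldimethylsilyl group, the dienes and the methylene lactone should be left alone.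

**Step 13**
Reactants: 26 8β-[benzyl(dimethyl)silyl]-3β-hydroxygermacra-1(10)E,4Z,11(13)-trien-12,6α-olide
Product: 27 8β-[benzyl(dimethyl)silyl]-3β-(3-methylbutanoyloxy)germacra-1(10)E,4Z,11(13)-trien-12,6α-olide
Conditions: isovaleric anhydride, DMAP (cat.), Et3N, CH2Cl2, 0 °C → rt
Reagents that add atoms: isovaleric anhydride, CC(C)CC(=O)OC(=O)CC(C)C
Why: DMAP-catalysed acylation of the only free hydroxyl group.

**Step 14**
Reactants: 27 8β-[benzyl(dimethyl)silyl]-3β-(3-methylbutanoyloxy)germacra-1(10)E,4Z,11(13)-trien-12,6α-olide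
Product: 30 1β,10α-epoxy-8β-hydroxy-3β-(3-methylbutanoyloxy)germacra-4Z,11(13)-dien-12,6α-olide, via silanol 28 (not isolated), via epoxy silanol 29 (not isolated)
Conditions: Bu4NF, THF, 0 °C; then mCPBA, KF, DMF, 0 °C → rt
Reagents that add atoms: 3-chloroperoxybenzoic acid, OOC(=O)c1cccc(Cl)c1
Why: Fluoride removes the benzyl group from silicon and the resulting silanol undergoes Tamao–Fleming oxidation with peracid/fluoride (carbon-to-oxygen shift with retention, hence 8β-OH), while the same peracid should epoxidise (Prilezhaev) the electron-rich 1(10)-olefin on its exposed face in the preferred lactone conformer (C-14 on the β face) to the 1β,10α-epoxide; the 4,5-olefin is deactivated by two allylic C–O bonds and the methylene lactone is electron-poor.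

**Step 15**
Reactants: 31 angelic acid, (Z)-2-methylbut-2-enoic acid
Product: 32 (Z)-2-methylbut-2-en-1-ol
Conditions: LiAlH4, Et2O, 0 °C
Reagents that add atoms: none
Why: Hydride reduction of the acid to the allylic alcohol with retention of the Z geometry.

**Step 16**
Reactants: 32 (Z)-2-methylbut-2-en-1-ol
Product: 33 [(2R,3S)-2,3-dimethyloxiran-2-yl]methanol
Conditions: Ti(OiPr)4 (cat.), D-(−)-diethyl tartrate (cat.), t-BuOOH, 4 Å molecular sieves, CH2Cl2, −20 °C
Reagents that add atoms: tert-butyl hydroperoxide, CC(C)(C)OO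
Why: Sharpless asymmetric epoxidation; the D-(−)-tartrate catalyst should deliver oxygen syn-stereospecifically to the olefin face that gives the (2R,3S)-epoxy alcohol.

**Step 17**
Reactants: 33 [(2R,3S)-2,3-dimethyloxiran-2-yl]methanol
Product: 35 (2S,3S)-2,3-dimethyloxirane-2-carboxylic acid, via epoxy aldehyde 34 (not isolated)
Conditions: TEMPO (cat.), PhI(OAc)2, MeCN/H2O, rt
Reagents that add atoms: water, O
Why: Oxoammonium oxidation of the primary alcohol through the aldehyde hydrate to the acid; the epoxide stereocentres are not touched (the C-2 descriptor changes only by priority).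

**Step 18**
Reactants: 30 1β,10α-epoxy-8β-hydroxy-3β-(3-methylbutanoyloxy)germacra-4Z,11(13)-dien-12,6α-olide, 35 (2S,3S)-2,3-dimethyloxirane-2-carboxylic acid
Product: 37 (1R,3S,6R,7R,8R,10R)-1,10-epoxy-8-[(2S,3S)-2,3-dimethyloxirane-2-carbonyloxy]-3-(3-methylbutanoyloxy)germacra-4Z,11(13)-dien-12,6-olide, via mixed anhydride 36 (not isolated)
Conditions: 35, 2,4,6-trichlorobenzoyl chloride, Et3N, toluene, rt; then 30, DMAP, toluene, rt → 40 °C
Reagents that add atoms: none
Why: Yamaguchi esterification, the method of choice for hindered secondary alcohols and α,α-disubstituted acids; it proceeds with retention at C-8 and without touching the epoxides.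

**Compound list**
1 | (S)-carvone, (5S)-2-methyl-5-(prop-1-en-2-yl)cyclohex-2-en-1-one | CC1=CC[C@@H](CC1=O)C(C)=C | starting material
2 | (1S,4S,6S)-1-methyl-4-(prop-1-en-2-yl)-7-oxabicyclo[4.1.0]heptan-2-one (epoxide trans to isopropenyl) | O=C1C[C@@H](C(C)=C)C[C@@H]2O[C@]12C | intermediate
3 | hydrazone of epoxy ketone 2 | NN=C1C[C@@H](C(C)=C)C[C@@H]2O[C@]12C | intermediate
4 | (1S,5R)-3-diazenyl-2-methyl-5-(prop-1-en-2-yl)cyclohex-2-en-1-ol | N=NC1=C(C)[C@@H](O)C[C@H](C(C)=C)C1 | intermediate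
5 | (1S,5R)-2-methyl-5-(prop-1-en-2-yl)cyclohex-2-en-1-ol (trans-carveol) | CC1=CC[C@@H](C(C)=C)C[C@@H]1O | intermediate
6 | tert-butyldimethyl{[(1S,5R)-2-methyl-5-(prop-1-en-2-yl)cyclohex-2-en-1-yl]oxy}silane | CC1=CC[C@@H](C(C)=C)C[C@@H]1O[Si](C)(C)C(C)(C)C | intermediate
7 | (4S,6R)-4-[(tert-butyldimethylsilyl)oxy]-3-methyl-6-(prop-1-en-2-yl)cyclohex-2-en-1-one | O=C1C=C(C)[C@@H](O[Si](C)(C)C(C)(C)C)C[C@@H]1C(C)=C | intermediate
8 | tert-butyl(but-3-yn-1-yloxy)dimethylsilane | C#CCCO[Si](C)(C)C(C)(C)C | starting material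
9 | lithium acetylide of 8 | [Li]C#CCCO[Si](C)(C)C(C)(C)C | intermediate
10 | benzyl{4-[(tert-butyldimethylsilyl)oxy]but-1-yn-1-yl}dimethylsilane | C[Si](C)(Cc1ccccc1)C#CCCO[Si](C)(C)C(C)(C)C | intermediate
11 | diisopropoxytitanium complex of alkyne 10 (titanacyclopropene) | CC(C)O[Ti]1(OC(C)C)C(CCO[Si](C)(C)C(C)(C)C)=C1[Si](C)(C)Cc1ccccc1 | intermediate
12 | 2-oxa-1-titanacyclopent-4-ene from 11 and 7 (Ti–O on the carbinol carbon, Ti–C on the silyl-bearing carbon) | CC(C)O[Ti]1(OC(C)C)O[C@@]2(C=C(C)[C@@H](O[Si](C)(C)C(C)(C)C)C[C@@H]2C(C)=C)C(CCO[Si](C)(C)C(C)(C)C)=C1[Si](C)(C)Cc1ccccc1 | intermediate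
13 | (1R,4S,6R)-1-{(E)-1-[benzyl(dimethyl)silyl]-4-[(tert-butyldimethylsilyl)oxy]but-1-en-2-yl}-4-[(tert-butyldimethylsilyl)oxy]-3-methyl-6-(prop-1-en-2-yl)cyclohex-2-en-1-ol | O[C@]1(/C(CCO[Si](C)(C)C(C)(C)C)=C/[Si](C)(C)Cc2ccccc2)C=C(C)[C@@H](O[Si](C)(C)C(C)(C)C)C[C@@H]1C(C)=C | intermediate
14 | potassium alkoxide of 13 | [K+].[O-][C@]1(/C(CCO[Si](C)(C)C(C)(C)C)=C/[Si](C)(C)Cc2ccccc2)C=C(C)[C@@H](O[Si](C)(C)C(C)(C)C)C[C@@H]1C(C)=C | intermediate
15 | potassium dienolate of 16 (C-6 oxide, C-6=C-7 with oxygen cis to C-8, 1(10)E, 4Z) | [K+].C1/C=C(C)/C[C@@H]([Si](C)(C)Cc2ccccc2)/C(CCO[Si](C)(C)C(C)(C)C)=C([O-])/C=C(/C)[C@H]1O[Si](C)(C)C(C)(C)C | intermediate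
16 | (2Z,4S,6E,9R,10S)-9-[benzyl(dimethyl)silyl]-4-[(tert-butyldimethylsilyl)oxy]-10-{2-[(tert-butyldimethylsilyl)oxy]ethyl}-3,7-dimethylcyclodeca-2,6-dien-1-one | O=C1/C=C(/C)[C@@H](O[Si](C)(C)C(C)(C)C)C/C=C(C)/C[C@@H]([Si](C)(C)Cc2ccccc2)[C@H]1CCO[Si](C)(C)C(C)(C)C | intermediate
17 | (1R,2Z,4S,6E,9R,10S)-9-[benzyl(dimethyl)silyl]-4-[(tert-butyldimethylsilyl)oxy]-10-{2-[(tert-butyldimethylsilyl)oxy]ethyl}-3,7-dimethylcyclodeca-2,6-dien-1-ol | O[C@@H]1/C=C(/C)[C@@H](O[Si](C)(C)C(C)(C)C)C/C=C(C)/C[C@@H]([Si](C)(C)Cc2ccccc2)[C@H]1CCO[Si](C)(C)C(C)(C)C | intermediate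
18 | (1R,2Z,4S,6E,9R,10S)-9-[benzyl(dimethyl)silyl]-4-[(tert-butyldimethylsilyl)oxy]-10-(2-hydroxyethyl)-3,7-dimethylcyclodeca-2,6-dien-1-ol | O[C@@H]1/C=C(/C)[C@@H](O[Si](C)(C)C(C)(C)C)C/C=C(C)/C[C@@H]([Si](C)(C)Cc2ccccc2)[C@H]1CCO | intermediate
19 | hydroxy aldehyde from 18 (C-12 aldehyde, 6α-OH) | O[C@@H]1/C=C(/C)[C@@H](O[Si](C)(C)C(C)(C)C)C/C=C(C)/C[C@@H]([Si](C)(C)Cc2ccccc2)[C@H]1CC=O | intermediate
20 | 12,6α-lactol of 19 (both anomers at C-12) | OC1O[C@@H]2/C=C(/C)[C@@H](O[Si](C)(C)C(C)(C)C)C/C=C(C)/C[C@@H]([Si](C)(C)Cc3ccccc3)[C@H]2C1 | intermediate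
21 | 8β-[benzyl(dimethyl)silyl]-3β-[(tert-butyldimethylsilyl)oxy]-13-norgermacra-1(10)E,4Z-dien-12,6α-olide (6β-H, 7α-H) | C1C(=O)O[C@@H]2/C=C(/C)[C@@H](O[Si](C)(C)C(C)(C)C)C/C=C(C)/C[C@@H]([Si](C)(C)Cc3ccccc3)[C@@H]12 | intermediate
22 | lithium enolate of lactone 21 | [Li+].C1=C([O-])O[C@@H]2/C=C(/C)[C@@H](O[Si](C)(C)C(C)(C)C)C/C=C(C)/C[C@@H]([Si](C)(C)Cc3ccccc3)[C@@H]12 | intermediate
23 | 11-[(dimethylamino)methyl] derivative of 21 (C-11 epimers, configuration without consequence) | CN(C)CC1C(=O)O[C@@H]2/C=C(/C)[C@@H](O[Si](C)(C)C(C)(C)C)C/C=C(C)/C[C@@H]([Si](C)(C)Cc3ccccc3)[C@@H]12 | intermediate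
24 | trimethylammonium iodide of 23 | C[N+](C)(C)CC1C(=O)O[C@@H]2/C=C(/C)[C@@H](O[Si](C)(C)C(C)(C)C)C/C=C(C)/C[C@@H]([Si](C)(C)Cc3ccccc3)[C@@H]12.[I-] | intermediate
25 | 8β-[benzyl(dimethyl)silyl]-3β-[(tert-butyldimethylsilyl)oxy]germacra-1(10)E,4Z,11(13)-trien-12,6α-olide | C=C1C(=O)O[C@@H]2/C=C(/C)[C@@H](O[Si](C)(C)C(C)(C)C)C/C=C(C)/C[C@@H]([Si](C)(C)Cc3ccccc3)[C@@H]12 | intermediate
26 | 8β-[benzyl(dimethyl)silyl]-3β-hydroxygermacra-1(10)E,4Z,11(13)-trien-12,6α-olide | C=C1C(=O)O[C@@H]2/C=C(/C)[C@@H](O)C/C=C(C)/C[C@@H]([Si](C)(C)Cc3ccccc3)[C@@H]12 | intermediate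
27 | 8β-[benzyl(dimethyl)silyl]-3β-(3-methylbutanoyloxy)germacra-1(10)E,4Z,11(13)-trien-12,6α-olide | C=C1C(=O)O[C@@H]2/C=C(/C)[C@@H](OC(=O)CC(C)C)C/C=C(C)/C[C@@H]([Si](C)(C)Cc3ccccc3)[C@@H]12 | intermediate
28 | 8β-[hydroxy(dimethyl)silyl]-3β-(3-methylbutanoyloxy)germacra-1(10)E,4Z,11(13)-trien-12,6α-olide | C=C1C(=O)O[C@@H]2/C=C(/C)[C@@H](OC(=O)CC(C)C)C/C=C(C)/C[C@@H]([Si](C)(C)O)[C@@H]12 | intermediate
29 | 1β,10α-epoxy-8β-[hydroxy(dimethyl)silyl]-3β-(3-methylbutanoyloxy)germacra-4Z,11(13)-dien-12,6α-olide | C=C1C(=O)O[C@@H]2/C=C(/C)[C@@H](OC(=O)CC(C)C)C[C@H]3O[C@]3(C)C[C@@H]([Si](C)(C)O)[C@@H]12 | intermediate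
30 | 1β,10α-epoxy-8β-hydroxy-3β-(3-methylbutanoyloxy)germacra-4Z,11(13)-dien-12,6α-olide | C=C1C(=O)O[C@@H]2/C=C(/C)[C@@H](OC(=O)CC(C)C)C[C@H]3O[C@]3(C)C[C@@H](O)[C@@H]12 | intermediate
31 | angelic acid, (Z)-2-methylbut-2-enoic acid | C/C=C(/C)C(=O)O | starting material
32 | (Z)-2-methylbut-2-en-1-ol | C/C=C(/C)CO | intermediate
33 | [(2R,3S)-2,3-dimethyloxiran-2-yl]methanol | OC[C@@]1(C)O[C@H]1C | intermediate
34 | (2S,3S)-2,3-dimethyloxirane-2-carbaldehyde | O=C[C@@]1(C)O[C@H]1C | intermediate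
35 | (2S,3S)-2,3-dimethyloxirane-2-carboxylic acid | OC(=O)[C@@]1(C)O[C@H]1C | intermediate
36 | (2S,3S)-2,3-dimethyloxirane-2-carboxylic 2,4,6-trichlorobenzoic anhydride | O=C(OC(=O)[C@@]1(C)O[C@H]1C)c1c(Cl)cc(Cl)cc1Cl | intermediate
37 | (1R,3S,6R,7R,8R,10R)-1,10-epoxy-8-[(2S,3S)-2,3-dimethyloxirane-2-carbonyloxy]-3-(3-methylbutanoyloxy)germacra-4Z,11(13)-dien-12,6-olide | C=C1C(=O)O[C@@H]2/C=C(/C)[C@@H](OC(=O)CC(C)C)C[C@H]3O[C@]3(C)C[C@@H](OC(=O)[C@@]3(C)O[C@H]3C)[C@@H]12 | target

**Step count.** Total: 18 steps. Longest linear sequence: 14 steps (1 to 37 through steps 1–4, 6–14 and 18); steps 5 and 15–17 make the two side fragments.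

**Steps most likely to fail**

Step 7 (key step). What may go wrong: the sigmatropic shift is slowed by the fully substituted C-7 and the silyl group at C-8, so that decomposition of the naked alkoxide competes with ring expansion. Fallback, setting out from 13 and coming back at 16: the neutral thermal oxy-Cope rearrangement. Carbinol 13 would be heated in N-methylpyrrolidone at about 190 °C in a base-washed sealed tube. The same chair [3,3] shift should give the enol F1, which ketonises to 16. Any 7-epimeric ketone F2 formed in the less selective ketonisation would be separated, re-equilibrated with DBU in toluene and recycled.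

Step 14. What may go wrong: over-oxidation; during the long peracid exposure that the carbon–silicon oxidation needs, the 4,5-olefin may also be epoxidised or the first-formed epoxide may open. Fallback, setting out from 27 and coming back at 37: the two oxidations are separated and the epoxide is made last. After Bu4NF, silanol 28 would be oxidised with 30% H2O2 and KHF2 in DMF (fluoride-buffered, non-basic peroxide conditions that should epoxidise neither olefin and spare the methylene lactone) to the 8β-alcohol F3. Yamaguchi esterification of F3 with mixed anhydride 36 would give the 1(10)-olefinic diester F4. mCPBA with NaHCO3 in CH2Cl2 at 0 °C should then epoxidise only the 1(10)-olefin to give 37.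

Step 4. What may go wrong: poor site selectivity of the allylic C–H oxidation (attack at the vinylic methyl group, at the silyloxy-bearing carbon or at the isopropenyl group) and over-oxidation. Fallback, setting out from 6 and coming back at 7: the carbonyl oxygen is brought in by an oxidative 1,3-transposition. mCPBA with NaHCO3 in CH2Cl2 at 0 °C would epoxidise the ring olefin anti to the silyloxy group to the epoxide F5. PhSeNa (from PhSeSePh and NaBH4 in EtOH) should open it at the secondary carbon to the hydroxy selenide F6. H2O2 would oxidise this to the selenoxide F7, whose syn-elimination gives the tertiary allylic alcohol F8. Pyridinium chlorochromate, [C5H5NH][CrO3Cl], in CH2Cl2 (Babler–Dauben oxidative transposition) should then deliver enone 7.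

**Further compounds**
F1 | step 7 | enol tautomer of ketone 16 (C-6 enol, C-6=C-7) | C1/C=C(C)/C[C@@H]([Si](C)(C)Cc2ccccc2)/C(CCO[Si](C)(C)C(C)(C)C)=C(O)/C=C(/C)[C@H]1O[Si](C)(C)C(C)(C)C
F2 | step 7 | 7-epimer of ketone 16 | O=C1/C=C(/C)[C@@H](O[Si](C)(C)C(C)(C)C)C/C=C(C)/C[C@@H]([Si](C)(C)Cc2ccccc2)[C@@H]1CCO[Si](C)(C)C(C)(C)C
F3 | step 14 | 8β-hydroxy-3β-(3-methylbutanoyloxy)germacra-1(10)E,4Z,11(13)-trien-12,6α-olide | C=C1C(=O)O[C@@H]2/C=C(/C)[C@@H](OC(=O)CC(C)C)C/C=C(C)/C[C@@H](O)[C@@H]12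
F4 | step 14 | 8β-[(2S,3S)-2,3-dimethyloxirane-2-carbonyloxy]-3β-(3-methylbutanoyloxy)germacra-1(10)E,4Z,11(13)-trien-12,6α-olide | C=C1C(=O)O[C@@H]2/C=C(/C)[C@@H](OC(=O)CC(C)C)C/C=C(C)/C[C@@H](OC(=O)[C@@]3(C)O[C@H]3C)[C@@H]12
F5 | step 4 | ring epoxide of silyl ether 6 (oxygen anti to the silyloxy group) | C[C@]12O[C@H]1C[C@@H](C(C)=C)C[C@@H]2O[Si](C)(C)C(C)(C)C
F6 | step 4 | hydroxy selenide from F5 (tertiary alcohol, phenylseleno group on the neighbouring secondary carbon, trans) | C[C@]1(O)[C@H]([Se]c2ccccc2)C[C@@H](C(C)=C)C[C@@H]1O[Si](C)(C)C(C)(C)C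
F7 | step 4 | selenoxide of F6 | C[C@]1(O)[C@H]([Se](=O)c2ccccc2)C[C@@H](C(C)=C)C[C@@H]1O[Si](C)(C)C(C)(C)C
F8 | step 4 | 6-[(tert-butyldimethylsilyl)oxy]-1-methyl-4-(prop-1-en-2-yl)cyclohex-2-en-1-ol (tertiary allylic alcohol, hydroxyl trans to the silyloxy group) | C[C@]1(O)C=C[C@@H](C(C)=C)C[C@@H]1O[Si](C)(C)C(C)(C)C
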